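**Plan**

- Retrosynthesis: after the three phenol protecting groups, the cuts are C4–C4a (ring C, anionic acylation), then O1–C2 (aryl ether), then C4a–Br, then the bond from C6 to the side chain together with the chain C1=C2 double bond.
- Forward, ring A: phloroglucinol is protected so that O1 differs from O5 and O7; the ten-carbon chain is attached at C6 by lithiation between the two SEM ethers, addition to (S)-citronellal and dehydration; O1 is then freed and C4a brominated.
- Forward, rings B and C: ring B enters as an (R)-β-hydroxy Weinreb amide and is joined to O1; ring C, the only ring made, closes last; two deprotections finish the synthesis.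
- Enabling feature: O1 is para to C6, so ring A with O5, O7 and the chain has a twofold axis through C6 and C8a. C4a and C8 are therefore equivalent, and bromination followed by closure can only lead to the 6-substituted flavanone.
- Stereochemistry: the chain centre is carried unchanged from (S)-citronellal. C2 comes from asymmetric hydrogenation of a β-keto ester to the (R)-carbinol, which is inverted to (S) in the etherification and never passes through a chalcone.

Key step: step 11

Assumption: SEM is 2-(trimethylsilyl)ethoxymethyl and TIPS is triisopropylsilyl; (S)-citronellal is taken at the highest commercial enantiomeric purity because its stereocentre becomes the side-chain centre unchanged, and carbinol 6 is carried on as the mixture of epimers at its new centre.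

**Route**

Step 1
Reactants: 1 benzene-1,3,5-triol (phloroglucinol)
Product: 2 5-(triisopropylsilyloxy)benzene-1,3-diol
Conditions: TIPSCl (1 equiv), imidazole, DMF, 0 °C to rt, threefold excess of 1
Reagents that add atoms: triisopropylsilyl chloride, CC(C)[Si](Cl)(C(C)C)C(C)C
Why: Silyl ether formation on a phenol, in which the three hydroxyls of 1 are equivalent, so an excess of the cheap, water-soluble triol should hold the reaction at the monoether, and the bulky silyl group marks the oxygen that becomes O1 without directing lithiation later.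

Step 2
Reactants: 2 5-(triisopropylsilyloxy)benzene-1,3-diol
Product: 3 1,3-bis(SEM-oxy)-5-(triisopropylsilyloxy)benzene
Conditions: SEMCl (2.4 equiv), i-Pr2NEt, CH2Cl2, 0 °C to rt
Reagents that add atoms: 2-(trimethylsilyl)ethoxymethyl chloride, C[Si](C)(C)CCOCCl
Why: Williamson-type O-alkylation of the two remaining phenols with an alkoxymethyl chloride under amine base should give the bis-acetal, whose oxygens protect O5 and O7 and act as paired directing groups in the next step, while the aryl silyl ether is inert to the amine.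

Step 3
Reactants: 3 1,3-bis(SEM-oxy)-5-(triisopropylsilyloxy)benzene; 4 (S)-citronellal, (3S)-3,7-dimethyloct-6-enal
Product: 6 (3S)-1-[2,6-bis(SEM-oxy)-4-(triisopropylsilyloxy)phenyl]-3,7-dimethyloct-6-en-1-ol (both C1 epimers), via aryllithium 5 (not isolated)
Conditions: n-BuLi (1.1 equiv), THF, 0 °C; then 4, −78 °C; then aqueous NH4Cl
Reagents that add atoms: none
Why: Directed ortho-metalation followed by 1,2-addition of the aryllithium to an aldehyde, in which the proton between the two SEM ethers is the only one flanked by two coordinating acetals, so lithiation should occur there (para to the silyloxy group) and the cold addition brings in all ten chain carbons with the stereocentre of 4 untouched, the new carbinol centre being left unselective because step 4 removes it.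

Step 4
Reactants: 6 (3S)-1-[2,6-bis(SEM-oxy)-4-(triisopropylsilyloxy)phenyl]-3,7-dimethyloct-6-en-1-ol
Product: 7 {4-[(1E,3S)-3,7-dimethylocta-1,6-dien-1-yl]-3,5-bis(SEM-oxy)phenoxy}triisopropylsilane
Conditions: Burgess reagent (Et3N+SO2N−CO2Me), PhMe, rt to 50 °C
Reagents that add atoms: none
Why: Burgess dehydration (syn-elimination of the sulfamate ester under neutral conditions), in which the carbinol carbon has β-hydrogens only on the chain CH2, so one regioisomer can form, the arrangement with aryl and alkyl anti should give the E-alkene, and the acetals, the remote trisubstituted alkene and the allylic stereocentre are not involved.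

Step 5
Reactants: 7 {4-[(1E,3S)-3,7-dimethylocta-1,6-dien-1-yl]-3,5-bis(SEM-oxy)phenoxy}triisopropylsilane
Product: 8 4-[(1E,3S)-3,7-dimethylocta-1,6-dien-1-yl]-3,5-bis(SEM-oxy)phenol
Conditions: TBAF, AcOH (1:1), THF, 0 °C to rt
Reagents that add atoms: none
Why: Fluoride-mediated cleavage of an aryl silyl ether should free O1 selectively, because SEM ethers need far more forcing fluoride conditions, and the acetic acid buffer keeps the electron-rich 4-alkenylphenol from standing as its phenoxide.

Step 6
Reactants: 8 4-[(1E,3S)-3,7-dimethylocta-1,6-dien-1-yl]-3,5-bis(SEM-oxy)phenol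
Product: 9 2-bromo-4-[(1E,3S)-3,7-dimethylocta-1,6-dien-1-yl]-3,5-bis(SEM-oxy)phenol
Conditions: NBS (1.0 equiv), CH2Cl2, −78 °C
Reagents that add atoms: N-bromosuccinimide, O=C1CCC(=O)N1Br
Why: Electrophilic aromatic bromination, in which the ring positions ortho to the free hydroxyl are the most nucleophilic sites of 8 and, being related by the twofold axis, give one and the same monobromide, while one equivalent of reagent at low temperature should leave both alkenes alone.

Step 7
Reactants: 10 ethyl 3-(4-hydroxyphenyl)-3-oxopropanoate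
Product: 11 ethyl 3-oxo-3-[4-(triisopropylsilyloxy)phenyl]propanoate
Conditions: TIPSCl, imidazole, DMF, rt
Reagents that add atoms: triisopropylsilyl chloride, CC(C)[Si](Cl)(C(C)C)C(C)C
Why: Silyl ether formation, in which the phenol of 10 is more acidic and more accessible than the keto-ester enol, so silylation should occur on the phenol oxygen and give a group that survives hydrogenation, Grignard and organolithium conditions.

Step 8
Reactants: 11 ethyl 3-oxo-3-[4-(triisopropylsilyloxy)phenyl]propanoate
Product: 12 ethyl (3R)-3-hydroxy-3-[4-(triisopropylsilyloxy)phenyl]propanoate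
Conditions: [RuCl2((S)-BINAP)] (0.5 mol %), H2 (50 atm), EtOH, 50 °C
Reagents that add atoms: none
Why: Noyori asymmetric hydrogenation of a β-keto ester, in which the chelated substrate is reduced on the face fixed by the (S)-configured diphosphine, which for an aryl ketone corresponds to the (R)-carbinol (aryl outranks CH2CO2Et in the descriptor), and a SEGPHOS-type ligand of the same axial sense can replace BINAP if higher enantiomeric purity is wanted.

Step 9
Reactants: 12 ethyl (3R)-3-hydroxy-3-[4-(triisopropylsilyloxy)phenyl]propanoate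
Product: 13 (3R)-3-hydroxy-N-methoxy-N-methyl-3-[4-(triisopropylsilyloxy)phenyl]propanamide
Conditions: MeNH(OMe)·HCl, i-PrMgCl, THF, −20 to 0 °C; then aqueous NH4Cl
Reagents that add atoms: N,O-dimethylhydroxylamine hydrochloride, CNOC.Cl
Why: Weinreb amide formation by aminolysis of the ester with a magnesium amide made in the flask, which should proceed at low temperature with the hydroxyl carried as its magnesium alkoxide, so that the benzylic carbinol is not cleaved by retro-aldol reaction and keeps its configuration.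

Step 10
Reactants: 9 2-bromo-4-[(1E,3S)-3,7-dimethylocta-1,6-dien-1-yl]-3,5-bis(SEM-oxy)phenol; 13 (3R)-3-hydroxy-N-methoxy-N-methyl-3-[4-(triisopropylsilyloxy)phenyl]propanamide
Product: 14 (3S)-3-{2-bromo-4-[(1E,3S)-3,7-dimethylocta-1,6-dien-1-yl]-3,5-bis(SEM-oxy)phenoxy}-N-methoxy-N-methyl-3-[4-(triisopropylsilyloxy)phenyl]propanamide
Conditions: PPh3, DIAD, PhMe, 0 °C to rt
Reagents that add atoms: none
Why: Mitsunobu etherification, in which the ortho-bromophenol is acidic enough to protonate the betaine and should displace the activated benzylic oxygen in an SN2 sense with inversion, turning the (R)-carbinol into the (S)-aryl ether that is C2 of the target, with toluene and low temperature chosen to suppress ionisation of the para-silyloxybenzylic centre and elimination to the cinnamamide.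

Step 11
Reactants: 14 (3S)-3-{2-bromo-4-[(1E,3S)-3,7-dimethylocta-1,6-dien-1-yl]-3,5-bis(SEM-oxy)phenoxy}-N-methoxy-N-methyl-3-[4-(triisopropylsilyloxy)phenyl]propanamide
Product: 17 (2S)-6-[(1E,3S)-3,7-dimethylocta-1,6-dien-1-yl]-5,7-bis(SEM-oxy)-2-[4-(triisopropylsilyloxy)phenyl]chroman-4-one, via aryllithium 15 (not isolated), via lithium hemiaminal alkoxide 16 (not isolated)
Conditions: t-BuLi (2.1 equiv), THF, −100 °C, then −78 °C; aqueous NH4Cl quench at −78 °C
Reagents that add atoms: none
Why: Two equivalents of t-BuLi (the second destroys the t-BuBr formed) should exchange the bromine at C4a faster at −100 °C than any proton is removed from C2 or C3, giving aryllithium 15, which is coordinated by the adjacent SEM oxygen and adds to the tethered amide carbonyl to form the chelated tetrahedral alkoxide 16, stable until the quench and therefore stopping at the ketone. The closest known reaction type is the Parham cyclisation of aryl bromides onto tethered Weinreb amides to give benzo-fused ketones, including chroman-4-ones from 3-(2-bromophenoxy)propanamides. Ring C is closed in a 6-exo-trig mode by formation of the C4–C4a bond. No stereocentre is created: C2 was set in step 10 and is not touched, ring C is never opened to a chalcone, and the chain centre is remote. The step needs chemoselectivity for exchange over proton transfer, since a C3 enolate could expel the aryloxide, and regioselectivity for the 6- over the 8-substituted flavanone; the first rests on the rate of exchange at low temperature and the cold buffered quench, the second on the twofold symmetry of ring A in 8, which made C4a and C8 the same position before bromination.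

Step 12
Reactants: 17 (2S)-6-[(1E,3S)-3,7-dimethylocta-1,6-dien-1-yl]-5,7-bis(SEM-oxy)-2-[4-(triisopropylsilyloxy)phenyl]chroman-4-one
Product: 18 (2S)-6-[(1E,3S)-3,7-dimethylocta-1,6-dien-1-yl]-5,7-dihydroxy-2-[4-(triisopropylsilyloxy)phenyl]chroman-4-one
Conditions: MgBr2·OEt2, n-BuSH, Et2O–MeNO2, rt
Reagents that add atoms: none
Why: Lewis acid cleavage of alkoxymethyl aryl ethers, in which MgBr2 coordinates the acetal oxygens (most strongly the one peri to the C4 carbonyl) and the thiol captures the released alkoxymethyl fragment so that it cannot alkylate C8, while the aryl silyl ether, both alkenes and the C2 ether should survive these non-basic conditions.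

Step 13
Reactants: 18 (2S)-6-[(1E,3S)-3,7-dimethylocta-1,6-dien-1-yl]-5,7-dihydroxy-2-[4-(triisopropylsilyloxy)phenyl]chroman-4-one
Product: 19 (2S)-6-[(1E,3S)-3,7-dimethylocta-1,6-dien-1-yl]-5,7-dihydroxy-2-(4-hydroxyphenyl)chroman-4-one (CNP0150993.1)
Conditions: HF·pyridine, pyridine, THF, 0 °C to rt
Reagents that add atoms: none
Why: Fluoride-mediated desilylation of an aryl silyl ether under buffered, non-basic conditions should free O4' last, so that the para-hydroxybenzylic C2–O1 bond never meets base and the (2S) configuration is kept.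

**Compound list**

1 | benzene-1,3,5-triol (phloroglucinol) | Oc1cc(O)cc(O)c1 | starting material
2 | 5-(triisopropylsilyloxy)benzene-1,3-diol | Oc1cc(O)cc(O[Si](C(C)C)(C(C)C)C(C)C)c1 | intermediate
3 | 1,3-bis(SEM-oxy)-5-(triisopropylsilyloxy)benzene | C[Si](C)(C)CCOCOc1cc(OCOCC[Si](C)(C)C)cc(O[Si](C(C)C)(C(C)C)C(C)C)c1 | intermediate
4 | (S)-citronellal, (3S)-3,7-dimethyloct-6-enal | CC(C)=CCC[C@H](C)CC=O | starting material
5 | [2,6-bis(SEM-oxy)-4-(triisopropylsilyloxy)phenyl]lithium | [Li]c1c(OCOCC[Si](C)(C)C)cc(O[Si](C(C)C)(C(C)C)C(C)C)cc1OCOCC[Si](C)(C)C | intermediate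
6 | (3S)-1-[2,6-bis(SEM-oxy)-4-(triisopropylsilyloxy)phenyl]-3,7-dimethyloct-6-en-1-ol, both C1 epimers | CC(C)=CCC[C@H](C)CC(O)c1c(OCOCC[Si](C)(C)C)cc(O[Si](C(C)C)(C(C)C)C(C)C)cc1OCOCC[Si](C)(C)C | intermediate
7 | {4-[(1E,3S)-3,7-dimethylocta-1,6-dien-1-yl]-3,5-bis(SEM-oxy)phenoxy}triisopropylsilane | CC(C)=CCC[C@H](C)/C=C/c1c(OCOCC[Si](C)(C)C)cc(O[Si](C(C)C)(C(C)C)C(C)C)cc1OCOCC[Si](C)(C)C | intermediate
8 | 4-[(1E,3S)-3,7-dimethylocta-1,6-dien-1-yl]-3,5-bis(SEM-oxy)phenol | CC(C)=CCC[C@H](C)/C=C/c1c(OCOCC[Si](C)(C)C)cc(O)cc1OCOCC[Si](C)(C)C | intermediate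
9 | 2-bromo-4-[(1E,3S)-3,7-dimethylocta-1,6-dien-1-yl]-3,5-bis(SEM-oxy)phenol | CC(C)=CCC[C@H](C)/C=C/c1c(OCOCC[Si](C)(C)C)cc(O)c(Br)c1OCOCC[Si](C)(C)C | intermediate
10 | ethyl 3-(4-hydroxyphenyl)-3-oxopropanoate | CCOC(=O)CC(=O)c1ccc(O)cc1 | starting material
11 | ethyl 3-oxo-3-[4-(triisopropylsilyloxy)phenyl]propanoate | CCOC(=O)CC(=O)c1ccc(O[Si](C(C)C)(C(C)C)C(C)C)cc1 | intermediate
12 | ethyl (3R)-3-hydroxy-3-[4-(triisopropylsilyloxy)phenyl]propanoate | CCOC(=O)C[C@@H](O)c1ccc(O[Si](C(C)C)(C(C)C)C(C)C)cc1 | intermediate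
13 | (3R)-3-hydroxy-N-methoxy-N-methyl-3-[4-(triisopropylsilyloxy)phenyl]propanamide | CON(C)C(=O)C[C@@H](O)c1ccc(O[Si](C(C)C)(C(C)C)C(C)C)cc1 | intermediate
14 | (3S)-3-{2-bromo-4-[(1E,3S)-3,7-dimethylocta-1,6-dien-1-yl]-3,5-bis(SEM-oxy)phenoxy}-N-methoxy-N-methyl-3-[4-(triisopropylsilyloxy)phenyl]propanamide | CC(C)=CCC[C@H](C)/C=C/c1c(OCOCC[Si](C)(C)C)cc(O[C@@H](CC(=O)N(C)OC)c2ccc(O[Si](C(C)C)(C(C)C)C(C)C)cc2)c(Br)c1OCOCC[Si](C)(C)C | intermediate
15 | aryllithium from 14 (lithium at C4a in place of bromine) | CC(C)=CCC[C@H](C)/C=C/c1c(OCOCC[Si](C)(C)C)cc(O[C@@H](CC(=O)N(C)OC)c2ccc(O[Si](C(C)C)(C(C)C)C(C)C)cc2)c([Li])c1OCOCC[Si](C)(C)C | intermediate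
16 | lithium alkoxide of the C4 N-methoxy-N-methyl hemiaminal of 17 (tetrahedral adduct, C4 unassigned) | CC(C)=CCC[C@H](C)/C=C/c1c(OCOCC[Si](C)(C)C)cc2c(c1OCOCC[Si](C)(C)C)C([O-])(N(C)OC)C[C@@H](c1ccc(O[Si](C(C)C)(C(C)C)C(C)C)cc1)O2.[Li+] | intermediate
17 | (2S)-6-[(1E,3S)-3,7-dimethylocta-1,6-dien-1-yl]-5,7-bis(SEM-oxy)-2-[4-(triisopropylsilyloxy)phenyl]chroman-4-one | CC(C)=CCC[C@H](C)/C=C/c1c(OCOCC[Si](C)(C)C)cc2c(c1OCOCC[Si](C)(C)C)C(=O)C[C@@H](c1ccc(O[Si](C(C)C)(C(C)C)C(C)C)cc1)O2 | intermediate
18 | (2S)-6-[(1E,3S)-3,7-dimethylocta-1,6-dien-1-yl]-5,7-dihydroxy-2-[4-(triisopropylsilyloxy)phenyl]chroman-4-one | CC(C)=CCC[C@H](C)/C=C/c1c(O)cc2c(c1O)C(=O)C[C@@H](c1ccc(O[Si](C(C)C)(C(C)C)C(C)C)cc1)O2 | intermediate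
19 | (2S)-6-[(1E,3S)-3,7-dimethylocta-1,6-dien-1-yl]-5,7-dihydroxy-2-(4-hydroxyphenyl)chroman-4-one | CC(C)=CCC[C@H](C)/C=C/c1c(O)cc2c(c1O)C(=O)C[C@@H](c1ccc(O)cc1)O2 | target

**Step count and risks**

Total step count: 13. Longest linear sequence: 10 steps (steps 1 to 6, then 10 to 13); the ring B branch (steps 7 to 9) joins at step 10.

Steps most likely to fail:

1. Step 11. Proton transfer from C3–H or C2–H to t-BuLi or to the aryllithium may compete with exchange and ring closure, and the resulting enolate would expel the aryloxide. The fallback sets out from phenol 8 and uses a softer organometallic from a different halide. N-Iodosuccinimide in CH2Cl2 at −78 °C should give 4-[(1E,3S)-3,7-dimethylocta-1,6-dien-1-yl]-2-iodo-3,5-bis(SEM-oxy)phenol F1. Mitsunobu etherification with 13 under the conditions of step 10 should then give (3S)-3-{4-[(1E,3S)-3,7-dimethylocta-1,6-dien-1-yl]-2-iodo-3,5-bis(SEM-oxy)phenoxy}-N-methoxy-N-methyl-3-[4-(triisopropylsilyloxy)phenyl]propanamide F2. Iodine–magnesium exchange with i-PrMgCl·LiCl in THF at −40 to 0 °C gives an arylmagnesium that is far less basic than 15 and should close onto the Weinreb amide, coming back to the route at 17.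

2. Step 10. Ionisation at the para-silyloxybenzylic carbon may erode the inversion, and dehydration toward the cinnamamide may compete. The fallback sets out from 13 and switches the donor on ring B off for the etherification.
   - TBAF/AcOH removes the silyl ether to give (3R)-3-hydroxy-3-(4-hydroxyphenyl)-N-methoxy-N-methylpropanamide F3.
   - Acetylation of the phenoxide alone (Ac2O, one equivalent of NaOH, water/THF, 0 °C) gives 4-{(1R)-1-hydroxy-3-[methoxy(methyl)amino]-3-oxopropyl}phenyl acetate F4, whose acetoxy group barely stabilises a benzylic cation.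
   - Mitsunobu reaction with 9 should give 4-[(1S)-1-{2-bromo-4-[(1E,3S)-3,7-dimethylocta-1,6-dien-1-yl]-3,5-bis(SEM-oxy)phenoxy}-3-[methoxy(methyl)amino]-3-oxopropyl]phenyl acetate F5.
   - Neutral deacetylation (NH4OAc, aqueous MeOH), chosen so that the para-hydroxybenzylic ether does not stand as a phenoxide, gives (3S)-3-{2-bromo-4-[(1E,3S)-3,7-dimethylocta-1,6-dien-1-yl]-3,5-bis(SEM-oxy)phenoxy}-3-(4-hydroxyphenyl)-N-methoxy-N-methylpropanamide F6.
   - TIPSCl/imidazole comes back to the route at 14.

3. Step 4. The sulfamate of the very electron-rich benzylic carbinol may ionise, with capture of the cation by the remote trisubstituted alkene or incomplete control of alkene geometry. The fallback sets out from 3 and 4 and forms the alkene without any benzylic leaving group. Aryllithium 5, generated as in step 3, is quenched with BrCl2CCCl2Br to give 2-bromo-1,3-bis(SEM-oxy)-5-(triisopropylsilyloxy)benzene F7. Aldehyde 4 is condensed with TsNHNH2 in MeOH to give N'-[(3S)-3,7-dimethyloct-6-en-1-ylidene]-4-methylbenzenesulfonohydrazide F8. Barluenga coupling of F7 and F8 (Pd2(dba)3, XPhos, LiOt-Bu, dioxane, 90 °C) proceeds through a palladium carbene, aryl migration and β-hydride elimination and should give the E-alkene directly, coming back to the route at 7.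

**Further compounds**

F1 | step 11 | 4-[(1E,3S)-3,7-dimethylocta-1,6-dien-1-yl]-2-iodo-3,5-bis(SEM-oxy)phenol | CC(C)=CCC[C@H](C)/C=C/c1c(OCOCC[Si](C)(C)C)cc(O)c(I)c1OCOCC[Si](C)(C)C
F2 | step 11 | (3S)-3-{4-[(1E,3S)-3,7-dimethylocta-1,6-dien-1-yl]-2-iodo-3,5-bis(SEM-oxy)phenoxy}-N-methoxy-N-methyl-3-[4-(triisopropylsilyloxy)phenyl]propanamide | CC(C)=CCC[C@H](C)/C=C/c1c(OCOCC[Si](C)(C)C)cc(O[C@@H](CC(=O)N(C)OC)c2ccc(O[Si](C(C)C)(C(C)C)C(C)C)cc2)c(I)c1OCOCC[Si](C)(C)C
F3 | step 10 | (3R)-3-hydroxy-3-(4-hydroxyphenyl)-N-methoxy-N-methylpropanamide | CON(C)C(=O)C[C@@H](O)c1ccc(O)cc1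
F4 | step 10 | 4-{(1R)-1-hydroxy-3-[methoxy(methyl)amino]-3-oxopropyl}phenyl acetate | CON(C)C(=O)C[C@@H](O)c1ccc(OC(C)=O)cc1
F5 | step 10 | 4-[(1S)-1-{2-bromo-4-[(1E,3S)-3,7-dimethylocta-1,6-dien-1-yl]-3,5-bis(SEM-oxy)phenoxy}-3-[methoxy(methyl)amino]-3-oxopropyl]phenyl acetate | CC(C)=CCC[C@H](C)/C=C/c1c(OCOCC[Si](C)(C)C)cc(O[C@@H](CC(=O)N(C)OC)c2ccc(OC(C)=O)cc2)c(Br)c1OCOCC[Si](C)(C)C
F6 | step 10 | (3S)-3-{2-bromo-4-[(1E,3S)-3,7-dimethylocta-1,6-dien-1-yl]-3,5-bis(SEM-oxy)phenoxy}-3-(4-hydroxyphenyl)-N-methoxy-N-methylpropanamide | CC(C)=CCC[C@H](C)/C=C/c1c(OCOCC[Si](C)(C)C)cc(O[C@@H](CC(=O)N(C)OC)c2ccc(O)cc2)c(Br)c1OCOCC[Si](C)(C)C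
F7 | step 4 | 2-bromo-1,3-bis(SEM-oxy)-5-(triisopropylsilyloxy)benzene | Brc1c(OCOCC[Si](C)(C)C)cc(O[Si](C(C)C)(C(C)C)C(C)C)cc1OCOCC[Si](C)(C)C
F8 | step 4 | N'-[(3S)-3,7-dimethyloct-6-en-1-ylidene]-4-methylbenzenesulfonohydrazide | CC(C)=CCC[C@H](C)CC=NNS(=O)(=O)c1ccc(C)cc1
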